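The earlier runs and the new flask were computed for an exercise; scatter was added.

Count what the nucleophile buys.

| setting | spring | dawn | elm | birch |
|---|---|---|---|---|
| solid electrophile | 13 mM | 9.5 mM | 19 mM | 19 mM |
| nucleophile | 19 mM | 19 mM | 38.0 mM | 19.0 mM |
| remark | run made earlier | run made earlier |  |  |
| time |  |  | 6.0 d | 6.0 d |

| run | time / d | solid electrophile / % | target / % |
|---|---|---|---|
| spring | 0.250 | 37 | 43 |
| spring | 0.417 | 6 | 56 |
| spring | 0.625 | 0 | 62 |
| spring | 1.04 | 2 | 68 |
| spring | 1.67 | 1 | 65 |
| spring | 2.50 | 0 | 70 |
| spring | 4.00 | 0 | 68 |
| dawn | 0.208 | 25 | 51 |
| dawn | 0.500 | 1 | 75 |
| dawn | 1.04 | 3 | 89 |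
| dawn | 1.67 | 0 | 84 |
| dawn | 2.00 | 0 | 91 |
| dawn | 3.00 | 0 | 91 |
| dawn | 4.00 | 0 | 86 |

(standard deviation of a reading: 2 percentage points)

- at the start none of the solid electrophile is in solution
- what has only dissolved of solid electrophile counts as not reacted

- part of the solid electrophile that has reacted (what has only dissolved counts as not reacted) at the end, elm
- part of the solid electrophile that has reacted (what has only dissolved counts as not reacted) at the end, birch
- what raising the concentration of nucleophile from its lowest to its highest value here does to the part of the solid electrophile that has reacted (what has only dissolved counts as not reacted) (changes below 5 percentage points count as none) (no change / it falls / it rises)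

Time is the first setting. By hand, a longer wait could add target, but the spring run reads 68 % at 1.04 d and 68 % at 4.00 d, so we expect nothing from six days.

The charge of solid electrophile is the second setting. By hand, more solid should give more target. Yet the readings on the plateau average 8.81 mM of target in spring and 8.38 mM in dawn, although spring got more solid than dawn and the nucleophile charge was the same. So we read nucleophile as the limiting reagent and define the price, the nucleophile charged per target made on the plateau: 2.21 from the two runs together. Birch has the same nucleophile charge, so we reckon 45.2 % reacted there.

Nucleophile is the third setting. At the same price, elm would reach 90.5 %. But we go round once more, on the price itself. If one nucleophile goes into each target, a price above 1 says that nucleophile goes elsewhere, and we assume a loss in which two nucleophiles meet, so that the extra per target grows in step with the nucleophile charge. The price in elm then becomes 3.42, and we commit to 58.4 % for elm, a rise of 13 percentage points from birch.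

The forecast gives 96 % (86 % to 100 %) for elm and 49 % (43 % to 55 %) for birch, and on the trend says it rises, holding that “roughly two nucleophiles are used per electrophile”; on elm our reckoning differs from it.

The flask gives 54.8 % for elm and 45.6 % for birch, and on the trend it rises, by 9.2 points.

    electrophile + nucleophile → acid set free + target (k = 0.0670 /M/s)
    nucleophile + acid set free ⇌ protonated nucleophile, settled at all times (K = 770 /M)
    2 nucleophile → self-condensation product (k = 0.00460 /M/s)
    solid electrophile ⇌ electrophile, rate k4*(cs4 - [electrophile]) while solid is left; crystals form when [electrophile] > cs4 (solubility = 13.0 mM, k = 3.10 × 10⁻⁵ /s)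

These results mean a price of 3.65 in elm and 2.19 in birch, against our 3.42 and 2.21. In birch, half of the target step's turnover is done by 0.185 d, earlier than half of the dissolving at 0.308 d. At the end of birch, free nucleophile stands at 0 % of its charge and dissolved electrophile at 54.4 % of the solid electrophile charged.

For a neighbour of birch charged with 76 mM of solid electrophile, we reckon at our price 8.59 mM of target, or 11.3 % of its charge. The computed flask gives 11.4 %.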